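**Strategy**

The synthesis rests on reading the Me2C–O–CH unit of the 2,2-dimethyloxolane ring (O1, C2–H, C3H2, C4–H, C5Me2) that bridges the 14-membered carbocycle as the acetone ketal of an allylic 1,2-diol. SnCl4 converts a trans-acetonide carrying an (E)-alkenyl group into this oxolane by Prins cyclisation and pinacol ring contraction: C4–C5 and C2–C3 form in one operation, and the allylic carbinol carbon is pushed out as a formyl group, later lost as CO. The precursor is thus a 1,3-dioxolane whose ketal carbon was introduced as a protecting group and whose stereocentres derive from dimethyl (R)-malate; the macrocycle is closed last by Horner–Wadsworth–Emmons olefination.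

Key step: step 9

Remark on the chemistry: the carbinol carbon made in step 7 is destroyed in step 9, and the phosphonate-bearing carbon of 23–26 becomes sp2 in step 14, so an epimeric mixture at either centre is acceptable. Compounds 18 and 19 are drawn as the expected major epimer; 23–26 are written without configuration at the phosphonate carbon.

**Route**

Step 1
Reactants: 1 dimethyl (R)-malate; 2 allyl bromide
Product: 3 dimethyl (2R,3S)-2-hydroxy-3-(prop-2-en-1-yl)butanedioate
Conditions: LiHMDS (2.2 equiv), THF, −78 → −20 °C; then 2, −78 → −10 °C; AcOH quench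
Reagents that add atoms: none
Why: Fráter–Seebach alkylation: the chelated lithium alkoxide–enolate dianion should be allylated anti to the C2–O bond, which sets the ester-bearing stereocentre (3S) relative to the malate carbinol carbon.

Step 2
Reactants: 3 dimethyl (2R,3S)-2-hydroxy-3-(prop-2-en-1-yl)butanedioate; 4 2-methoxypropene
Product: 5 dimethyl (2R,3S)-2-[(2-methoxypropan-2-yl)oxy]-3-(prop-2-en-1-yl)butanedioate
Conditions: 4 (3 equiv), PPTS (cat.), CH2Cl2, 0 °C; Et3N quench
Reagents that add atoms: none
Why: acid-catalysed addition of the hydroxyl to the enol ether gives the mixed-ketal ether, which protects the alcohol and already places the future gem-dimethyl ring carbon on this oxygen.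

Step 3
Reactants: 5 dimethyl (2R,3S)-2-[(2-methoxypropan-2-yl)oxy]-3-(prop-2-en-1-yl)butanedioate
Product: 6 methyl (2S)-2-[(1R)-1-[(2-methoxypropan-2-yl)oxy]-2-oxoethyl]pent-4-enoate
Conditions: DIBAL-H (1.05 equiv), CH2Cl2, −78 °C; MeOH, then aq. Rochelle salt; used crude
Reagents that add atoms: none
Why: partial ester reduction: the α-alkoxy ester is more electrophilic and less hindered than the α-branched ester, and its aluminium hemiacetal is held by the neighbouring oxygen until work-up, so reduction should stop at the aldehyde at this carbon only.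

Step 4
Reactants: 7 (4-bromobut-1-yn-1-yl)trimethylsilane; 8 propyne; 9 oxirane
Product: 13 (3Z)-4-methyl-8-(trimethylsilyl)oct-3-en-7-yn-1-ol, via alkyl Grignard reagent 10 (not isolated), via alkylcopper 11 (not isolated), via (Z)-alkenylcopper 12 (not isolated)
Conditions: Mg, THF; CuBr·SMe2 (1 equiv), Et2O–Me2S, −45 °C; 8, −25 °C; 1-pentynyllithium (from 1-pentyne, n-BuLi), DMPU, then 9, −78 → −20 °C; aq. NH4Cl
Reagents that add atoms: none
Why: syn carbocupration of propyne puts the alkyl group on the internal carbon and copper cis to it on the terminal carbon, and opening of oxirane by the derived mixed cuprate retains the alkenyl geometry, which fixes the (Z)-trisubstituted alkene (the silylalkyne is inert to carbocupration).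

Step 5
Reactants: 13 (3Z)-4-methyl-8-(trimethylsilyl)oct-3-en-7-yn-1-ol
Product: 14 [(5Z)-8-chloro-5-methyloct-5-en-1-yn-1-yl]trimethylsilane
Conditions: PPh3, N-chlorosuccinimide, THF, 0 °C → rt
Reagents that add atoms: N-chlorosuccinimide, O=C1CCC(=O)N1Cl
Why: Appel-type chlorination of the primary alcohol through the alkoxyphosphonium salt (SN2) gives a chloride that is inert in steps 6–10 and serves as the electrophile in step 11.

Step 6
Reactants: 14 [(5Z)-8-chloro-5-methyloct-5-en-1-yn-1-yl]trimethylsilane
Product: 15 (5Z)-8-chloro-5-methyloct-5-en-1-yne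
Conditions: K2CO3, MeOH, rt
Reagents that add atoms: none
Why: base-mediated methanolysis of the alkynyl C–Si bond frees the terminal alkyne without touching the alkyl chloride or the alkene.

Step 7
Reactants: 15 (5Z)-8-chloro-5-methyloct-5-en-1-yne; 6 methyl (2S)-2-[(1R)-1-[(2-methoxypropan-2-yl)oxy]-2-oxoethyl]pent-4-enoate
Product: 18 methyl (2S)-2-[(1R,2R,3E,7Z)-10-chloro-2-hydroxy-1-[(2-methoxypropan-2-yl)oxy]-7-methyldeca-3,7-dien-1-yl]pent-4-enoate, via alkenylzirconocene 16 (not isolated), via alkenyl(methyl)zinc 17 (not isolated)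
Conditions: Cp2Zr(H)Cl, CH2Cl2, rt; Me2Zn, −65 °C; then 6, −65 → 0 °C; aq. NaHCO3; used at once
Reagents that add atoms: none
Why: syn, anti-Markovnikov hydrozirconation gives the (E)-alkenylzirconocene, Zr→Zn transmetalation gives an alkenylzinc that adds to the aldehyde but not to the esters, and chelation of zinc between the aldehyde and α-ketal oxygens should favour the (R)-carbinol (syn diol); the epimer is tolerable because this carbon becomes the formyl carbon in step 9.

Step 8
Reactants: 18 methyl (2S)-2-[(1R,2R,3E,7Z)-10-chloro-2-hydroxy-1-[(2-methoxypropan-2-yl)oxy]-7-methyldeca-3,7-dien-1-yl]pent-4-enoate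
Product: 19 methyl (2S)-2-[(4R,5R)-5-[(1E,5Z)-8-chloro-5-methylocta-1,5-dien-1-yl]-2,2-dimethyl-1,3-dioxolan-4-yl]pent-4-enoate
Conditions: PPTS (cat.), 4 Å MS, CH2Cl2, rt
Reagents that add atoms: none
Why: intramolecular transketalisation: the mixed ketal ionises to its oxocarbenium ion, which the neighbouring hydroxyl captures with loss of methanol to give the trans-4,5-disubstituted acetonide, expected to be faster than lactonisation of that hydroxyl onto the ester.

Step 9
Reactants: 19 methyl (2S)-2-[(4R,5R)-5-[(1E,5Z)-8-chloro-5-methylocta-1,5-dien-1-yl]-2,2-dimethyl-1,3-dioxolan-4-yl]pent-4-enoate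
Product: 20 methyl (2S)-2-[(2S,3R,4R)-4-[(3Z)-6-chloro-3-methylhex-3-en-1-yl]-3-formyl-5,5-dimethyloxolan-2-yl]pent-4-enoate
Conditions: SnCl4 (2.2 equiv), 2,6-di-tert-butyl-4-methylpyridine (0.3 equiv), CH2Cl2, −78 → −23 °C; aq. NaHCO3 at −40 °C
Reagents that add atoms: none
Why: SnCl4 opens the dioxolane at the allylic oxygen to give the 2-propylidene oxocarbenium ion on the other oxygen; its carbon is attacked by the distal alkene carbon through a six-membered chair (new C4–C5 bond of the oxolane), and the positive charge developing at the proximal alkene carbon is discharged by a 1,2-shift of the oxygen-bearing ring carbon away from the stannyloxy carbon (new C2–C3 bond), which leaves as the formyl group. The closest known reaction type is the Prins cyclisation–pinacol rearrangement of acetals and ketals of allylic 1,2-diols to 3-acyltetrahydrofurans. The oxolane therefore closes in two stages within one operation: a 6-endo-trig Prins closure to an incipient oxan-4-yl cation, then ring contraction by the pinacol shift. C2 migrates with retention and keeps the malate-derived configuration; C4 is fixed in the chair, where the (E)-alkene holds its chain equatorial and the oxocarbenium methyl cis to the ring carbon forbids an axial ester-bearing substituent, so the two substituents end up trans; C3 is formed with the formyl group cis to the C2 substituent and loses its stereogenicity in step 10. The step needs chemoselectivity for the allylic alkene over the trisubstituted and terminal alkenes, which only this alkene can meet through a six-membered transition state, and ring contraction in preference to hydride shift, which the syn-diol geometry (C–O axial, C–H equatorial at the carbinol carbon) should secure; ketal opening in the unproductive direction is reversible.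

Step 10
Reactants: 20 methyl (2S)-2-[(2S,3R,4R)-4-[(3Z)-6-chloro-3-methylhex-3-en-1-yl]-3-formyl-5,5-dimethyloxolan-2-yl]pent-4-enoate
Product: 21 methyl (2S)-2-[(2S,4R)-4-[(3Z)-6-chloro-3-methylhex-3-en-1-yl]-5,5-dimethyloxolan-2-yl]pent-4-enoate
Conditions: RhCl(PPh3)3 (1.1 equiv), toluene, 110 °C
Reagents that add atoms: none
Why: Tsuji–Wilkinson decarbonylation (oxidative addition of the formyl C–H bond, CO de-insertion, C–H reductive elimination) replaces CHO by H at C3 and leaves the C2 and C4 stereocentres untouched.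

Step 11
Reactants: 21 methyl (2S)-2-[(2S,4R)-4-[(3Z)-6-chloro-3-methylhex-3-en-1-yl]-5,5-dimethyloxolan-2-yl]pent-4-enoate; 22 methyl 2-(diethoxyphosphoryl)acetate
Product: 23 methyl (2S)-2-[(2S,4R)-4-[(3Z)-7-(diethoxyphosphoryl)-8-methoxy-3-methyl-8-oxooct-3-en-1-yl]-5,5-dimethyloxolan-2-yl]pent-4-enoate
Conditions: NaH, 22 (3 equiv), Bu4NI (cat.), DMF, 70 °C
Reagents that add atoms: none
Why: SN2 alkylation of the sodium phosphonoacetate carbanion by the primary chloride under iodide catalysis; the weakly basic stabilised anion should not epimerise the α-ester stereocentre.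

Step 12
Reactants: 23 methyl (2S)-2-[(2S,4R)-4-[(3Z)-7-(diethoxyphosphoryl)-8-methoxy-3-methyl-8-oxooct-3-en-1-yl]-5,5-dimethyloxolan-2-yl]pent-4-enoate
Product: 25 methyl (2S)-2-[(2S,4R)-4-[(3Z)-7-(diethoxyphosphoryl)-8-methoxy-3-methyl-8-oxooct-3-en-1-yl]-5,5-dimethyloxolan-2-yl]-5-hydroxypentanoate, via B-alkyl-9-BBN 24 (not isolated)
Conditions: 9-BBN, THF, 0 °C → rt; then 30% H2O2, aq. NaOAc, 0 °C
Reagents that add atoms: hydrogen peroxide, OO
Why: anti-Markovnikov hydroboration–oxidation: the bulky borane reacts with the monosubstituted alkene far faster than with the trisubstituted one, and the buffered oxidation spares the esters and the phosphonate.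

Step 13
Reactants: 25 methyl (2S)-2-[(2S,4R)-4-[(3Z)-7-(diethoxyphosphoryl)-8-methoxy-3-methyl-8-oxooct-3-en-1-yl]-5,5-dimethyloxolan-2-yl]-5-hydroxypentanoate
Product: 26 methyl (2S)-2-[(2S,4R)-4-[(3Z)-7-(diethoxyphosphoryl)-8-methoxy-3-methyl-8-oxooct-3-en-1-yl]-5,5-dimethyloxolan-2-yl]-5-oxopentanoate
Conditions: Dess–Martin periodinane, NaHCO3, CH2Cl2, 0 °C → rt
Reagents that add atoms: none
Why: Dess–Martin oxidation of the primary alcohol to the aldehyde under buffered, non-basic conditions that leave the acidic phosphonoacetate unchanged.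

Step 14
Reactants: 26 methyl (2S)-2-[(2S,4R)-4-[(3Z)-7-(diethoxyphosphoryl)-8-methoxy-3-methyl-8-oxooct-3-en-1-yl]-5,5-dimethyloxolan-2-yl]-5-oxopentanoate
Product: 27 dimethyl (1R,4Z,8E,12S,13S)-4,15,15-trimethyl-14-oxabicyclo[11.2.1]hexadeca-4,8-diene-8,12-dicarboxylate (target)
Conditions: LiCl, DBU, MeCN, rt, high dilution (syringe-pump addition of 26)
Reagents that add atoms: none
Why: intramolecular Horner–Wadsworth–Emmons olefination under mild lithium chloride/amine conditions closes the 14-membered ring, and the α-substituted phosphonoacetate should give the (E)-trisubstituted enoate with the ester trans to the new chain carbon.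

**Compound list**

1 | dimethyl (R)-malate | COC(=O)C[C@@H](O)C(=O)OC | starting material
2 | allyl bromide | C=CCBr | starting material
3 | dimethyl (2R,3S)-2-hydroxy-3-(prop-2-en-1-yl)butanedioate | C=CC[C@H](C(=O)OC)[C@@H](O)C(=O)OC | intermediate
4 | 2-methoxypropene | COC(C)=C | starting material
5 | dimethyl (2R,3S)-2-[(2-methoxypropan-2-yl)oxy]-3-(prop-2-en-1-yl)butanedioate | C=CC[C@H](C(=O)OC)[C@@H](OC(C)(C)OC)C(=O)OC | intermediate
6 | methyl (2S)-2-[(1R)-1-[(2-methoxypropan-2-yl)oxy]-2-oxoethyl]pent-4-enoate | C=CC[C@H](C(=O)OC)[C@@H](OC(C)(C)OC)C=O | intermediate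
7 | (4-bromobut-1-yn-1-yl)trimethylsilane | C[Si](C)(C)C#CCCBr | starting material
8 | propyne | CC#C | starting material
9 | oxirane (ethylene oxide) | C1CO1 | starting material
10 | [4-(trimethylsilyl)but-3-yn-1-yl]magnesium bromide | C[Si](C)(C)C#CCC[Mg]Br | intermediate
11 | [4-(trimethylsilyl)but-3-yn-1-yl]copper(I) | C[Si](C)(C)C#CCC[Cu] | intermediate
12 | [(1Z)-2-methyl-6-(trimethylsilyl)hex-1-en-5-yn-1-yl]copper(I) | C[Si](C)(C)C#CCC/C(C)=C\[Cu] | intermediate
13 | (3Z)-4-methyl-8-(trimethylsilyl)oct-3-en-7-yn-1-ol | C[Si](C)(C)C#CCC/C(C)=C\CCO | intermediate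
14 | [(5Z)-8-chloro-5-methyloct-5-en-1-yn-1-yl]trimethylsilane | C[Si](C)(C)C#CCC/C(C)=C\CCCl | intermediate
15 | (5Z)-8-chloro-5-methyloct-5-en-1-yne | C#CCC/C(C)=C\CCCl | intermediate
16 | chloro[(1E,5Z)-8-chloro-5-methylocta-1,5-dien-1-yl]bis(cyclopentadienyl)zirconium | ClCC/C=C(C)\CC/C=C/[Zr](Cl)(C1C=CC=C1)C1C=CC=C1 | intermediate
17 | [(1E,5Z)-8-chloro-5-methylocta-1,5-dien-1-yl](methyl)zinc | ClCC/C=C(C)\CC/C=C/[Zn]C | intermediate
18 | methyl (2S)-2-[(1R,2R,3E,7Z)-10-chloro-2-hydroxy-1-[(2-methoxypropan-2-yl)oxy]-7-methyldeca-3,7-dien-1-yl]pent-4-enoate | C=CC[C@H](C(=O)OC)[C@@H](OC(C)(C)OC)[C@H](O)/C=C/CC/C(C)=C\CCCl | intermediate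
19 | methyl (2S)-2-[(4R,5R)-5-[(1E,5Z)-8-chloro-5-methylocta-1,5-dien-1-yl]-2,2-dimethyl-1,3-dioxolan-4-yl]pent-4-enoate | C=CC[C@H](C(=O)OC)[C@H]1OC(C)(C)O[C@@H]1/C=C/CC/C(C)=C\CCCl | intermediate
20 | methyl (2S)-2-[(2S,3R,4R)-4-[(3Z)-6-chloro-3-methylhex-3-en-1-yl]-3-formyl-5,5-dimethyloxolan-2-yl]pent-4-enoate | C=CC[C@H](C(=O)OC)[C@@H]1[C@H](C=O)[C@@H](CC/C(C)=C\CCCl)C(C)(C)O1 | intermediate
21 | methyl (2S)-2-[(2S,4R)-4-[(3Z)-6-chloro-3-methylhex-3-en-1-yl]-5,5-dimethyloxolan-2-yl]pent-4-enoate | C=CC[C@H](C(=O)OC)[C@@H]1C[C@@H](CC/C(C)=C\CCCl)C(C)(C)O1 | intermediate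
22 | methyl 2-(diethoxyphosphoryl)acetate | CCOP(=O)(CC(=O)OC)OCC | starting material
23 | methyl (2S)-2-[(2S,4R)-4-[(3Z)-7-(diethoxyphosphoryl)-8-methoxy-3-methyl-8-oxooct-3-en-1-yl]-5,5-dimethyloxolan-2-yl]pent-4-enoate (mixture at the phosphonate carbon) | C=CC[C@H](C(=O)OC)[C@@H]1C[C@@H](CC/C(C)=C\CCC(C(=O)OC)P(=O)(OCC)OCC)C(C)(C)O1 | intermediate
24 | B-alkyl-9-borabicyclo[3.3.1]nonane adduct of 23 at the terminal alkene carbon | B1(CCC[C@H](C(=O)OC)[C@@H]3C[C@@H](CC/C(C)=C\CCC(C(=O)OC)P(=O)(OCC)OCC)C(C)(C)O3)C2CCCC1CCC2 | intermediate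
25 | methyl (2S)-2-[(2S,4R)-4-[(3Z)-7-(diethoxyphosphoryl)-8-methoxy-3-methyl-8-oxooct-3-en-1-yl]-5,5-dimethyloxolan-2-yl]-5-hydroxypentanoate | OCCC[C@H](C(=O)OC)[C@@H]1C[C@@H](CC/C(C)=C\CCC(C(=O)OC)P(=O)(OCC)OCC)C(C)(C)O1 | intermediate
26 | methyl (2S)-2-[(2S,4R)-4-[(3Z)-7-(diethoxyphosphoryl)-8-methoxy-3-methyl-8-oxooct-3-en-1-yl]-5,5-dimethyloxolan-2-yl]-5-oxopentanoate | O=CCC[C@H](C(=O)OC)[C@@H]1C[C@@H](CC/C(C)=C\CCC(C(=O)OC)P(=O)(OCC)OCC)C(C)(C)O1 | intermediate
27 | dimethyl (1R,4Z,8E,12S,13S)-4,15,15-trimethyl-14-oxabicyclo[11.2.1]hexadeca-4,8-diene-8,12-dicarboxylate | COC(=O)/C1=C/CC[C@H](C(=O)OC)[C@@H]2C[C@@H](CC/C(C)=C\CC1)C(C)(C)O2 | target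

**Step count and risks**

Total step count: 14. Longest linear sequence: 11 steps (steps 1–3 or 4–6, then 7–14).

Steps most likely to fail:

Step 9. After the first C–C bond has formed, the cationic centre may be consumed by hydride shift, proton loss or chloride capture faster than by the ring-contracting shift; the weakly nucleophilic 1,2-disubstituted alkene may also react too slowly with the ketone-derived oxocarbenium ion. The fallback sets out from 19 and comes back at 20, making the two bonds in separate operations. SnBr4 in CH2Cl2 at −78 °C is used so that the oxan-4-yl cation is captured by bromide, which should give the Prins bromohydrin methyl (2S)-2-[(2R,3S,4R,5S)-4-bromo-5-[(3Z)-6-chloro-3-methylhex-3-en-1-yl]-3-hydroxy-6,6-dimethyloxan-2-yl]pent-4-enoate F1 with an equatorial bromide. F1 is used directly and treated with AgBF4 and 2,6-di-tert-butylpyridine in CH2Cl2; the ring C–C bond anti-periplanar to the C–Br bond then migrates (semipinacol ring contraction) to give 20.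

Step 10. Oxidative addition at the hindered formyl group may be slow, and the rhodium hydride so formed may move the terminal double bond into the chain. The fallback sets out from 20 and comes back at 21 by a radical route. Pinnick oxidation (NaClO2, NaH2PO4, 2-methylbut-2-ene) should give the C3 carboxylic acid corresponding to 20 F2. Coupling with N-hydroxypyridine-2-thione (DCC, DMAP) gives its thiohydroxamate ester F3. Photolysis of F3 in neat tert-butanethiol (Barton reductive decarboxylation) gives 21; the high thiol concentration is meant to outrun 5-exo cyclisation of the C3 radical onto the allyl group.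

Step 3. Reduction may run on to the primary alcohol or also touch the second ester. The fallback sets out from 5 and comes back at 6 by separating ester differentiation from reduction. Saponification of the more electrophilic α-alkoxy ester (LiOH, 1 equiv, THF–H2O, 0 °C) should give the mono-acid (2R,3S)-3-(methoxycarbonyl)-2-[(2-methoxypropan-2-yl)oxy]hex-5-enoic acid F4, handled as its lithium salt. Coupling (EDC, HOBt, MeNHOMe·HCl, N-methylmorpholine) gives the N-methoxy-N-methylamide F5, and DIBAL-H at −78 °C then stops at aldehyde 6 through the chelated hemiaminal.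

Further compounds
F1 | step 9 | methyl (2S)-2-[(2R,3S,4R,5S)-4-bromo-5-[(3Z)-6-chloro-3-methylhex-3-en-1-yl]-3-hydroxy-6,6-dimethyloxan-2-yl]pent-4-enoate | C=CC[C@H](C(=O)OC)[C@H]1OC(C)(C)[C@H](CC/C(C)=C\CCCl)[C@@H](Br)[C@H]1O
F2 | step 10 | C3 carboxylic acid corresponding to aldehyde 20 (CHO replaced by CO2H, same configuration) | C=CC[C@H](C(=O)OC)[C@@H]1[C@H](C(=O)O)[C@@H](CC/C(C)=C\CCCl)C(C)(C)O1
F3 | step 10 | N-hydroxypyridine-2-thione (2-thioxopyridin-1(2H)-yl) ester of F2 | C=CC[C@H](C(=O)OC)[C@@H]1[C@H](C(=O)ON2C=CC=CC2=S)[C@@H](CC/C(C)=C\CCCl)C(C)(C)O1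
F4 | step 3 | (2R,3S)-3-(methoxycarbonyl)-2-[(2-methoxypropan-2-yl)oxy]hex-5-enoic acid | C=CC[C@H](C(=O)OC)[C@@H](OC(C)(C)OC)C(=O)O
F5 | step 3 | methyl (2S)-2-[(1R)-2-[methoxy(methyl)amino]-1-[(2-methoxypropan-2-yl)oxy]-2-oxoethyl]pent-4-enoate | C=CC[C@H](C(=O)OC)[C@@H](OC(C)(C)OC)C(=O)N(C)OC
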